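The runs were generated by integration with constants of no real substance; noise was put on by code.

I began from what the five flasks held constant, 22 mM of free monomer and 2.5 mol% of initiator, while the transfer agent moved from flask to flask.

in all of them: free monomer 22 mM; initiator 2.5 mol%

| flask | transfer agent | remark | time |
|---|---|---|---|
| theta | 0.46 mM | run made earlier |  |
| beta | 0.49 mM | run made earlier |  |
| delta | 0.63 mM | run made earlier |  |
| Sunday's | 0.660 mM |  | 8.0 h |
| Thursday's | 0.400 mM |  | 8.0 h |

| theta: time / h | theta: monomer in chains / % | beta: time / h | beta: monomer in chains / % | delta: time / h | delta: monomer in chains / % |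
|---|---|---|---|---|---|
| 0.333 | 4.6 | 0.333 | 4.4 | 0.333 | 4.4 |
| 0.667 | 6.4 | 0.667 | 6.5 | 0.667 | 6.8 |
| 1.00 | 8.6 | 1.00 | 8.2 | 1.00 | 7.3 |
| 2.00 | 11.9 | 2.00 | 11.3 | 2.00 | 9.6 |
| 4.00 | 16.0 | 4.00 | 16.1 | 4.00 | 12.4 |

(each reading ± 0.5 percentage points)

- the average divides the monomer in chains by the number of chains begun, living and dead together
- the earlier runs do not show the number of chains; that part of a forecast is a guess

* which of the two ends with the longer chains by the average number of monomer units in a chain (chains begun, living or dead) ("neither" if they lie within 10%) (Sunday's / Thursday's / neither)
* average number of monomer units in a chain (chains begun, living or dead) at the end, Sunday's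
* average number of monomer units in a chain (chains begun, living or dead) at the end, Thursday's

My own reckoning froze the chain count: if each initiator begins one chain and each transfer agent ends one, the average length is the share of free monomer in chains divided by the initiator loading, and what separates the flasks is the kill ratio, transfer agent charged per initiator charged, 0.727 for Thursday's and 1.20 for Sunday's. On that count, a ratio below 1 should leave a share of one minus the ratio living and adding monomer, while above 1 growth should stall. The readings hinted at this, though weakly at their scatter: between 2.00 h and 4.00 h the delta run, at ratio 1.15, gained 2.8 percentage points, and the theta run, at 0.836, gained 4.1 points. So I expected Sunday's near 4.96 units, the delta run's last reading over the loading, and Thursday's above the theta run's 6.40.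

The forecast gave Thursday's, with 4.7 for Sunday's and 11 for Thursday's, counting chains as “the transfer agent plus some initiator-derived chains”, where my count made them equal.

The flask gave Thursday's, with 5.33 for Sunday's and 10.8 for Thursday's.

    free monomer + initiator → living end + monomer in chains (k = 580 M⁻¹ h⁻¹)
    living end + transfer agent → dead chain (kL = 2400 M⁻¹ h⁻¹)
    2 initiator → spent initiator (k = 310 M⁻¹ h⁻¹)
    free monomer + living end → monomer in chains + living end, rate k4*[living end]*[free monomer] (k = 170 M⁻¹ h⁻¹)

The two flasks differ in transfer agent, and that difference is the main reason for the gap in length, 10.8 units for Thursday's against 5.33 with Sunday's charge of transfer agent: Thursday's ended with 27.3% of its initiator charge as living ends, against 27.3% reckoned from the kill ratio, and its monomer in chains rose from 18.1% to 26.5% over the second half, while Sunday's kept 2.07% and rose from 11.7% to 13.1%. The neighbour flask, Sunday's with 6.2 mol% of initiator, had a kill ratio of 0.484, which pointed to 51.6% staying living; it ended with 48.4% of its initiator charge as living ends and reached 10.5 units.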